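**Strategy**

The plan rests on opening the dihydropyranone ring (O1, C2, C3=C4, C5, C6) across C5–C6 and O1–C2. Because C6 is the only ring stereocentre and C2–C5 form an unbranched four-carbon unit with the alkene at C3=C4, the ring maps onto a hetero-Diels–Alder adduct of an aldehyde and (E)-1-methoxybutadiene. One chromium(III)-catalysed cycloaddition joins the fragments, closes the ring, places the alkene and sets C6 by catalyst control; the acetal carbon C2 is then oxidised to the lactone carbonyl. The aldehyde partner is (3R,5R,7R)-3,5,7-tris(tert-butyldimethylsilyloxy)docosanal, built from hexadecanal by three reagent-controlled allylboration, silylation and ozonolysis cycles.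

Key step: step 10

Assumption: the sense of induction of both chiral reagents is taken from their established behaviour with unbranched aldehydes, where the (+)-α-pinene-derived allylborane adds to the Si face and the (1R,2S)-aminoindanol chromium complex directs the diene to the Re face, so its (1S,2R) enantiomer is specified for Si-face attack.

Remark: some R/S labels at silyloxy carbons differ between intermediates only because CIP priorities change; no centre is inverted anywhere in the route.

**Route**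

Step 1
Reactants: 1 hexadecanal; 2 (−)-B-allyldiisopinocampheylborane
Product: 4 (R)-nonadec-1-en-4-ol, via borinate ester 3 (not isolated)
Conditions: 2 (1 M in pentane), Et2O, −78 °C; then 3 M NaOH, 30% H2O2, 0 °C to rt
Reagents that add atoms: none
Why: Brown allylboration through a closed chair (Zimmerman–Traxler) transition state, in which the isopinocampheyl groups of the (+)-α-pinene-derived borane steer the allyl group to the Si face of the aldehyde and should set C4 as R (the future C6'); oxidative work-up releases the alcohol.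

Step 2
Reactants: 4 (R)-nonadec-1-en-4-ol
Product: 5 (R)-4-(tert-butyldimethylsilyloxy)nonadec-1-ene
Conditions: TBSOTf, 2,6-lutidine, CH2Cl2, −78 to 0 °C
Reagents that add atoms: tert-butyldimethylsilyl triflate, CC(C)(C)[Si](C)(C)OS(=O)(=O)C(F)(F)F
Why: Silyl ether formation with the silyl triflate and a hindered base is fast on a secondary homoallylic alcohol and does not touch the stereocentre.

Step 3
Reactants: 5 (R)-4-(tert-butyldimethylsilyloxy)nonadec-1-ene
Product: 7 (R)-3-(tert-butyldimethylsilyloxy)octadecanal, via ozonide 6 (not isolated)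
Conditions: O3, CH2Cl2, −78 °C; then PPh3, −78 °C to rt
Reagents that add atoms: ozone, [O-][O+]=O
Why: Ozonolysis (Criegee mechanism) cleaves only the terminal alkene, and phosphine reduction of the ozonide gives the aldehyde without affecting the silyl ether or the β-stereocentre.

Step 4
Reactants: 7 (R)-3-(tert-butyldimethylsilyloxy)octadecanal; 2 (−)-B-allyldiisopinocampheylborane
Product: 9 (4S,6R)-6-(tert-butyldimethylsilyloxy)henicos-1-en-4-ol, via borinate ester 8 (not isolated)
Conditions: 2 (1 M in pentane), Et2O, −78 °C; then 3 M NaOH, 30% H2O2, 0 °C to rt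
Reagents that add atoms: none
Why: Brown allylboration under reagent control; the same borane again adds to the Si face of a β-silyloxy aldehyde whose own 1,3-bias is weak without chelation, which should set C4 as S, syn to the C6 silyloxy group (the future C4').

Step 5
Reactants: 9 (4S,6R)-6-(tert-butyldimethylsilyloxy)henicos-1-en-4-ol
Product: 10 (4S,6R)-4,6-bis(tert-butyldimethylsilyloxy)henicos-1-ene
Conditions: TBSOTf, 2,6-lutidine, CH2Cl2, −78 to 0 °C
Reagents that add atoms: tert-butyldimethylsilyl triflate, CC(C)(C)[Si](C)(C)OS(=O)(=O)C(F)(F)F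
Why: Silyl ether formation; the triflate silylates the more hindered secondary alcohol cleanly, and any 1,3-silyl migration beforehand would be harmless because both oxygens end up silylated.

Step 6
Reactants: 10 (4S,6R)-4,6-bis(tert-butyldimethylsilyloxy)henicos-1-ene
Product: 12 (3R,5R)-3,5-bis(tert-butyldimethylsilyloxy)icosanal, via ozonide 11 (not isolated)
Conditions: O3, CH2Cl2, −78 °C; then PPh3, −78 °C to rt
Reagents that add atoms: ozone, [O-][O+]=O
Why: Ozonolysis with reductive work-up, as in step 3; the only oxidisable group is the terminal alkene.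

Step 7
Reactants: 12 (3R,5R)-3,5-bis(tert-butyldimethylsilyloxy)icosanal; 2 (−)-B-allyldiisopinocampheylborane
Product: 14 (4S,6S,8R)-6,8-bis(tert-butyldimethylsilyloxy)tricos-1-en-4-ol, via borinate ester 13 (not isolated)
Conditions: 2 (1 M in pentane), Et2O, −78 °C; then 3 M NaOH, 30% H2O2, 0 °C to rt
Reagents that add atoms: none
Why: Third Brown allylboration with the same borane; Si-face addition under reagent control should set C4 as S, syn to the neighbouring silyloxy centre (the future C2').

Step 8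
Reactants: 14 (4S,6S,8R)-6,8-bis(tert-butyldimethylsilyloxy)tricos-1-en-4-ol
Product: 15 (4S,6R,8R)-4,6,8-tris(tert-butyldimethylsilyloxy)tricos-1-ene
Conditions: TBSOTf, 2,6-lutidine, CH2Cl2, −78 to 0 °C
Reagents that add atoms: tert-butyldimethylsilyl triflate, CC(C)(C)[Si](C)(C)OS(=O)(=O)C(F)(F)F
Why: Silyl ether formation on the last free carbinol, giving a uniformly protected, non-chelating triol array.

Step 9
Reactants: 15 (4S,6R,8R)-4,6,8-tris(tert-butyldimethylsilyloxy)tricos-1-ene
Product: 17 (3R,5R,7R)-3,5,7-tris(tert-butyldimethylsilyloxy)docosanal, via ozonide 16 (not isolated)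
Conditions: O3, CH2Cl2, −78 °C; then PPh3, −78 °C to rt; aldehyde dried azeotropically and used at once
Reagents that add atoms: ozone, [O-][O+]=O
Why: Ozonolysis with reductive work-up as before; the β-silyloxy aldehyde is taken straight into the cycloaddition to avoid elimination on storage.

Step 10
Reactants: 17 (3R,5R,7R)-3,5,7-tris(tert-butyldimethylsilyloxy)docosanal; 18 (E)-1-methoxybuta-1,3-diene
Product: 19 (2R,6S)-2-methoxy-6-[(2S,4R,6R)-2,4,6-tris(tert-butyldimethylsilyloxy)henicosyl]-5,6-dihydro-2H-pyran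
Conditions: Cr(III)Cl complex of the tridentate Schiff base from (1S,2R)-1-amino-2-indanol and 3-(1-adamantyl)-2-hydroxy-5-methylbenzaldehyde (5 mol %), 4 Å MS, 18 (3 equiv), neat or minimal t-BuOMe, rt
Reagents that add atoms: none
Why: The Lewis-acidic Cr(III) centre binds the aldehyde oxygen and the diene adds in a concerted, asynchronous endo [4+2] cycloaddition, with C5–C6 (diene CH2 terminus to carbonyl carbon) forming ahead of O1–C2; this is the known Cr(III)–Schiff base hetero-Diels–Alder reaction of 1-alkoxybutadienes with unactivated aliphatic aldehydes. The six-membered ring is closed by intermolecular cycloaddition of the 4π diene with the 2π C=O group, so both ring bonds form in one event and the C3=C4 alkene is left in place. C6 (S) is set by the catalyst, whose (1S,2R) enantiomer should expose the Si face of the aldehyde, while C2 (R, methoxy cis to the side chain) follows from the endo transition state and is erased later. Regioselectivity comes from the methoxy group, which makes the unsubstituted diene terminus the nucleophilic end and so places the acetal carbon next to the ring oxygen. The step needs catalyst control to override any bias of the C3 silyloxy centre; that centre is β to the carbonyl and carries a bulky, non-chelating silyl ether, so its own facial preference should be small. Molecular sieves and the absence of Brønsted acid or base should keep the aldehyde from enolising or losing silanol.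

Step 11
Reactants: 19 (2R,6S)-2-methoxy-6-[(2S,4R,6R)-2,4,6-tris(tert-butyldimethylsilyloxy)henicosyl]-5,6-dihydro-2H-pyran
Product: 20 (6S)-6-[(2S,4R,6R)-2,4,6-tris(tert-butyldimethylsilyloxy)henicosyl]-5,6-dihydro-2H-pyran-2-ol
Conditions: PPTS (cat.), acetone/H2O 9:1, rt
Reagents that add atoms: water, O
Why: Acid-catalysed hydrolysis of the allylic methyl acetal proceeds through a conjugated oxocarbenium ion under conditions too mild to cleave secondary TBS ethers; C6 is not involved and C2 becomes an anomeric mixture.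

Step 12
Reactants: 20 (6S)-6-[(2S,4R,6R)-2,4,6-tris(tert-butyldimethylsilyloxy)henicosyl]-5,6-dihydro-2H-pyran-2-ol
Product: 21 (S)-6-[(2S,4R,6R)-2,4,6-tris(tert-butyldimethylsilyloxy)henicosyl]-5,6-dihydro-2H-pyran-2-one
Conditions: activated MnO2 (excess), CH2Cl2, rt
Reagents that add atoms: none
Why: Manganese dioxide oxidation of the allylic hemiacetal hydroxyl gives the conjugated δ-lactone, erasing the C2 stereocentre and leaving the silyl ethers and C6 untouched.

Step 13
Reactants: 21 (S)-6-[(2S,4R,6R)-2,4,6-tris(tert-butyldimethylsilyloxy)henicosyl]-5,6-dihydro-2H-pyran-2-one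
Product: 22 (S)-6-[(2R,4R,6R)-2,4,6-trihydroxyhenicosyl]-5,6-dihydro-2H-pyran-2-one
Conditions: 48% aq. HF, MeCN/THF, 0 °C to rt
Reagents that add atoms: none
Why: Acidic fluoride desilylation cleaves the three secondary silyl ethers without forming alkoxides, so conjugate addition of the C2' hydroxyl to C4 and opening of the lactone should be avoided.

**Compound list**

1 | hexadecanal | CCCCCCCCCCCCCCCC=O | starting material
2 | (−)-B-allyldiisopinocampheylborane, the enantiomer derived from (+)-α-pinene | C=CCB([C@@H]1C[C@@H]2C[C@H]([C@H]1C)C2(C)C)[C@@H]1C[C@@H]2C[C@H]([C@H]1C)C2(C)C | starting material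
3 | (R)-nonadec-1-en-4-yl diisopinocampheylborinate | CCCCCCCCCCCCCCC[C@@H](OB([C@@H]1C[C@@H]2C[C@H]([C@H]1C)C2(C)C)[C@@H]1C[C@@H]2C[C@H]([C@H]1C)C2(C)C)CC=C | intermediate
4 | (R)-nonadec-1-en-4-ol | CCCCCCCCCCCCCCC[C@@H](O)CC=C | intermediate
5 | (R)-4-(tert-butyldimethylsilyloxy)nonadec-1-ene | CCCCCCCCCCCCCCC[C@@H](O[Si](C)(C)C(C)(C)C)CC=C | intermediate
6 | 3-[(R)-2-(tert-butyldimethylsilyloxy)heptadecyl]-1,2,4-trioxolane (ring carbon unspecified, epimer mixture) | CCCCCCCCCCCCCCC[C@@H](O[Si](C)(C)C(C)(C)C)CC1OCOO1 | intermediate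
7 | (R)-3-(tert-butyldimethylsilyloxy)octadecanal | CCCCCCCCCCCCCCC[C@@H](O[Si](C)(C)C(C)(C)C)CC=O | intermediate
8 | (4S,6R)-6-(tert-butyldimethylsilyloxy)henicos-1-en-4-yl diisopinocampheylborinate | CCCCCCCCCCCCCCC[C@@H](O[Si](C)(C)C(C)(C)C)C[C@@H](OB([C@@H]1C[C@@H]2C[C@H]([C@H]1C)C2(C)C)[C@@H]1C[C@@H]2C[C@H]([C@H]1C)C2(C)C)CC=C | intermediate
9 | (4S,6R)-6-(tert-butyldimethylsilyloxy)henicos-1-en-4-ol | CCCCCCCCCCCCCCC[C@@H](O[Si](C)(C)C(C)(C)C)C[C@@H](O)CC=C | intermediate
10 | (4S,6R)-4,6-bis(tert-butyldimethylsilyloxy)henicos-1-ene | CCCCCCCCCCCCCCC[C@@H](O[Si](C)(C)C(C)(C)C)C[C@@H](O[Si](C)(C)C(C)(C)C)CC=C | intermediate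
11 | 3-[(2R,4R)-2,4-bis(tert-butyldimethylsilyloxy)nonadecyl]-1,2,4-trioxolane (ring carbon unspecified, epimer mixture) | CCCCCCCCCCCCCCC[C@@H](O[Si](C)(C)C(C)(C)C)C[C@@H](O[Si](C)(C)C(C)(C)C)CC1OCOO1 | intermediate
12 | (3R,5R)-3,5-bis(tert-butyldimethylsilyloxy)icosanal | CCCCCCCCCCCCCCC[C@@H](O[Si](C)(C)C(C)(C)C)C[C@@H](O[Si](C)(C)C(C)(C)C)CC=O | intermediate
13 | (4S,6S,8R)-6,8-bis(tert-butyldimethylsilyloxy)tricos-1-en-4-yl diisopinocampheylborinate | CCCCCCCCCCCCCCC[C@@H](O[Si](C)(C)C(C)(C)C)C[C@@H](O[Si](C)(C)C(C)(C)C)C[C@@H](OB([C@@H]1C[C@@H]2C[C@H]([C@H]1C)C2(C)C)[C@@H]1C[C@@H]2C[C@H]([C@H]1C)C2(C)C)CC=C | intermediate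
14 | (4S,6S,8R)-6,8-bis(tert-butyldimethylsilyloxy)tricos-1-en-4-ol | CCCCCCCCCCCCCCC[C@@H](O[Si](C)(C)C(C)(C)C)C[C@@H](O[Si](C)(C)C(C)(C)C)C[C@@H](O)CC=C | intermediate
15 | (4S,6R,8R)-4,6,8-tris(tert-butyldimethylsilyloxy)tricos-1-ene | CCCCCCCCCCCCCCC[C@@H](O[Si](C)(C)C(C)(C)C)C[C@@H](O[Si](C)(C)C(C)(C)C)C[C@@H](O[Si](C)(C)C(C)(C)C)CC=C | intermediate
16 | 3-[(2R,4R,6R)-2,4,6-tris(tert-butyldimethylsilyloxy)henicosyl]-1,2,4-trioxolane (ring carbon unspecified, epimer mixture) | CCCCCCCCCCCCCCC[C@@H](O[Si](C)(C)C(C)(C)C)C[C@@H](O[Si](C)(C)C(C)(C)C)C[C@@H](O[Si](C)(C)C(C)(C)C)CC1OCOO1 | intermediate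
17 | (3R,5R,7R)-3,5,7-tris(tert-butyldimethylsilyloxy)docosanal | CCCCCCCCCCCCCCC[C@@H](O[Si](C)(C)C(C)(C)C)C[C@@H](O[Si](C)(C)C(C)(C)C)C[C@@H](O[Si](C)(C)C(C)(C)C)CC=O | intermediate
18 | (E)-1-methoxybuta-1,3-diene | CO/C=C/C=C | starting material
19 | (2R,6S)-2-methoxy-6-[(2S,4R,6R)-2,4,6-tris(tert-butyldimethylsilyloxy)henicosyl]-5,6-dihydro-2H-pyran (2,6-cis; side chain all-syn) | CCCCCCCCCCCCCCC[C@@H](O[Si](C)(C)C(C)(C)C)C[C@@H](O[Si](C)(C)C(C)(C)C)C[C@@H](O[Si](C)(C)C(C)(C)C)C[C@@H]1CC=C[C@H](OC)O1 | intermediate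
20 | (6S)-6-[(2S,4R,6R)-2,4,6-tris(tert-butyldimethylsilyloxy)henicosyl]-5,6-dihydro-2H-pyran-2-ol (C2 unspecified, anomer mixture) | CCCCCCCCCCCCCCC[C@@H](O[Si](C)(C)C(C)(C)C)C[C@@H](O[Si](C)(C)C(C)(C)C)C[C@@H](O[Si](C)(C)C(C)(C)C)C[C@@H]1CC=CC(O)O1 | intermediate
21 | (S)-6-[(2S,4R,6R)-2,4,6-tris(tert-butyldimethylsilyloxy)henicosyl]-5,6-dihydro-2H-pyran-2-one | CCCCCCCCCCCCCCC[C@@H](O[Si](C)(C)C(C)(C)C)C[C@@H](O[Si](C)(C)C(C)(C)C)C[C@@H](O[Si](C)(C)C(C)(C)C)C[C@@H]1CC=CC(=O)O1 | intermediate
22 | (S)-6-[(2R,4R,6R)-2,4,6-trihydroxyhenicosyl]-5,6-dihydro-2H-pyran-2-one | CCCCCCCCCCCCCCC[C@@H](O)C[C@@H](O)C[C@@H](O)C[C@@H]1CC=CC(=O)O1 | target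

**Totals and risks**

Total step count: 13. Longest linear sequence: 13 steps (1 to 22).

Steps most likely to fail:

1. Step 10. The hindered β-branched aldehyde may react sluggishly with the weakly nucleophilic diene, the catalyst may fail to override the resident C3 centre (poor facial selectivity at C6), or silanol may be eliminated from the aldehyde during a long reaction. The fallback sets out from 17 and returns to the route at 21, bypassing steps 11 and 12.
   - A fourth allylboration of 17 with 2 (Et2O, −78 °C; NaOH, H2O2) should give, by way of (4S,6S,8R,10R)-6,8,10-tris(tert-butyldimethylsilyloxy)pentacos-1-en-4-yl diisopinocampheylborinate F1, the homoallylic alcohol (4S,6S,8R,10R)-6,8,10-tris(tert-butyldimethylsilyloxy)pentacos-1-en-4-ol F2, whose carbinol is the future C6.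
   - Acylation with acryloyl chloride (Et3N, cat. DMAP, CH2Cl2, 0 °C) gives (4S,6S,8R,10R)-6,8,10-tris(tert-butyldimethylsilyloxy)pentacos-1-en-4-yl prop-2-enoate F3.
   - Ring-closing metathesis (second-generation Grubbs catalyst, CH2Cl2, 40 °C, dilute) closes the lactone 21 with loss of ethylene.

2. Step 11. Acetal hydrolysis may be slow enough to compete with partial loss of silyl ethers, or the lactol may open to the hydroxy-enal and isomerise from Z to E, after which it cannot reclose. The fallback sets out from 19 and returns at 21 without passing through 20. Pyridinium chlorochromate in CH2Cl2 at rt should convert the allylic acetal directly into the lactone by chromium-assisted ionisation and oxidation of the resulting chromate ester, with loss of methanol and no aqueous acid. It makes no compound outside the list.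

3. Step 7. Reagent control may be eroded by the two resident silyloxy centres and by slow addition to the more hindered aldehyde, giving C4 epimers that are hard to separate. The fallback sets out from 9 and returns at 17, replacing steps 5 to 9 by five steps in which the new carbinol is set by substrate (thermodynamic) control.
   - Cross-metathesis of 9 with methyl acrylate (second-generation Grubbs catalyst, CH2Cl2, 40 °C) should give methyl (2E,5S,7R)-7-(tert-butyldimethylsilyloxy)-5-hydroxydocos-2-enoate F4.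
   - Benzaldehyde and catalytic KOt-Bu (THF, 0 °C) convert it, by hemiacetal formation and intramolecular oxa-Michael addition, into the all-equatorial benzylidene acetal methyl 2-[(2R,4R,6S)-6-[(R)-2-(tert-butyldimethylsilyloxy)heptadecyl]-2-phenyl-1,3-dioxan-4-yl]acetate F5, with the new C–O bond syn to the existing one.
   - Hydrogenolysis (H2, Pd(OH)2/C, EtOAc) frees methyl (3R,5S,7R)-7-(tert-butyldimethylsilyloxy)-3,5-dihydroxydocosanoate F6.
   - Silylation (TBSOTf, 2,6-lutidine, CH2Cl2) gives methyl (3R,5R,7R)-3,5,7-tris(tert-butyldimethylsilyloxy)docosanoate F7.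
   - DIBAL-H (CH2Cl2, −78 °C) reduces the ester to aldehyde 17.

Further compounds
F1 | step 10 | (4S,6S,8R,10R)-6,8,10-tris(tert-butyldimethylsilyloxy)pentacos-1-en-4-yl diisopinocampheylborinate | CCCCCCCCCCCCCCC[C@@H](O[Si](C)(C)C(C)(C)C)C[C@@H](O[Si](C)(C)C(C)(C)C)C[C@@H](O[Si](C)(C)C(C)(C)C)C[C@@H](OB([C@@H]1C[C@@H]2C[C@H]([C@H]1C)C2(C)C)[C@@H]1C[C@@H]2C[C@H]([C@H]1C)C2(C)C)CC=C
F2 | step 10 | (4S,6S,8R,10R)-6,8,10-tris(tert-butyldimethylsilyloxy)pentacos-1-en-4-ol | CCCCCCCCCCCCCCC[C@@H](O[Si](C)(C)C(C)(C)C)C[C@@H](O[Si](C)(C)C(C)(C)C)C[C@@H](O[Si](C)(C)C(C)(C)C)C[C@@H](O)CC=C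
F3 | step 10 | (4S,6S,8R,10R)-6,8,10-tris(tert-butyldimethylsilyloxy)pentacos-1-en-4-yl prop-2-enoate | CCCCCCCCCCCCCCC[C@@H](O[Si](C)(C)C(C)(C)C)C[C@@H](O[Si](C)(C)C(C)(C)C)C[C@@H](O[Si](C)(C)C(C)(C)C)C[C@@H](OC(=O)C=C)CC=C
F0 | step 11 | none | none
F4 | step 7 | methyl (2E,5S,7R)-7-(tert-butyldimethylsilyloxy)-5-hydroxydocos-2-enoate | CCCCCCCCCCCCCCC[C@@H](O[Si](C)(C)C(C)(C)C)C[C@@H](O)C/C=C/C(=O)OC
F5 | step 7 | methyl 2-[(2R,4R,6S)-6-[(R)-2-(tert-butyldimethylsilyloxy)heptadecyl]-2-phenyl-1,3-dioxan-4-yl]acetate | CCCCCCCCCCCCCCC[C@@H](O[Si](C)(C)C(C)(C)C)C[C@@H]1C[C@H](CC(=O)OC)O[C@H](c2ccccc2)O1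
F6 | step 7 | methyl (3R,5S,7R)-7-(tert-butyldimethylsilyloxy)-3,5-dihydroxydocosanoate | CCCCCCCCCCCCCCC[C@@H](O[Si](C)(C)C(C)(C)C)C[C@@H](O)C[C@@H](O)CC(=O)OC
F7 | step 7 | methyl (3R,5R,7R)-3,5,7-tris(tert-butyldimethylsilyloxy)docosanoate | CCCCCCCCCCCCCCC[C@@H](O[Si](C)(C)C(C)(C)C)C[C@@H](O[Si](C)(C)C(C)(C)C)C[C@@H](O[Si](C)(C)C(C)(C)C)CC(=O)OC
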